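**Retrosynthetic overview**

1. The target is 2,8-dimethyl-3-hexaprenylnaphthalene-1,4-dione (8-methylmenaquinone-6). Quinone ring B is cut at C4–C4a and at C1–C2, giving a benzamide fragment (C1, C8a, C4a and the C8 methyl on benzene ring A) and a three-carbon fragment (C4, C3, C2) that already carries the hexaprenyl chain and the C2 methyl.
2. Enabling feature: C1 is a benzoyl carbon ortho to C4a, so a diethylamide on a 2-bromo-6-methylbenzene ring supplies the aryl anion at C4a (from C–Br) and then the acyl acceptor at C1. The tetrasubstituted C2=C3 bond holds C4 and C1 cis, so a (Z)-3-stannyl-2-hexaprenylbut-2-enal delivers C4 as an aldehyde and C2 as a latent vinyl anion with the regiochemistry fixed.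
3. Three-carbon fragment: ethyl acetoacetate is alkylated with hexaprenyl bromide, converted to the chelation-controlled Z enol triflate, stannylated, then reduced and oxidised to the enal.
4. Hexaprenyl bromide: two farnesyl units are joined head to tail by sulfone alkylation and reductive desulfonylation.
5. Ring order: ring A is bought; ring B is closed last, in the key step, and brought to the quinone oxidation level in the same pot.

Key step: step 13

Remark: "hexaprenyl" means the (2E,6E,10E,14E,18E)-3,7,11,15,19,23-hexamethyltetracosa-2,6,10,14,18,22-hexaen-1-yl group. The target has no stereocentre, so only the five E double bonds and the cis placement of tin and carbonyl in the three-carbon fragment need control; the racemic centres formed in 6, 7, 11, 20 and 22 are all erased later.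
Remark: (2E,6E)-farnesyl acetate, (2E,6E)-farnesyl bromide, ethyl acetoacetate and 2-bromo-6-methylbenzoic acid are taken as the commercial starting materials; all-E-hexaprenol is not assumed to be available and is built.

**Route**

Step 1
Reactants: 1 (2E,6E)-farnesyl acetate
Product: 2 (2E,6E,10E)-12-hydroxy-3,7,11-trimethyldodeca-2,6,10-trien-1-yl acetate
Conditions: SeO2 (cat.), t-BuOOH, salicylic acid (cat.), CH2Cl2, 0 °C → rt
Reagents that add atoms: tert-butyl hydroperoxide CC(C)(C)OO (terminal oxidant; the oxygen is delivered through SeO2, O=[Se]=O)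
Why: Catalytic SeO2 allylic oxidation (ene reaction, then [2,3]-sigmatropic shift) should attack the most electron-rich terminal trisubstituted alkene at its E methyl group, giving the 10E allylic alcohol, while the alkene next to the acetate is deactivated.

Step 2
Reactants: 2 (2E,6E,10E)-12-hydroxy-3,7,11-trimethyldodeca-2,6,10-trien-1-yl acetate
Product: 3 (2E,6E,10E)-12-bromo-3,7,11-trimethyldodeca-2,6,10-trien-1-yl acetate
Conditions: CBr4, PPh3, CH2Cl2, 0 °C
Reagents that add atoms: carbon tetrabromide BrC(Br)(Br)Br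
Why: The Appel reaction converts the primary allylic alcohol to the bromide under neutral conditions by direct displacement, which should keep the 10E geometry and the acetate.

Step 3
Reactants: 4 (2E,6E)-farnesyl bromide
Product: 5 (2E,6E)-farnesyl phenyl sulfone
Conditions: PhSO2Na, DMF, rt
Reagents that add atoms: sodium benzenesulfinate [Na+].[O-]S(=O)c1ccccc1
Why: S-alkylation of the sulfinate by the primary allylic bromide (SN2) should give the allylic sulfone with the 2E,6E geometry untouched.

Step 4
Reactants: 5 (2E,6E)-farnesyl phenyl sulfone; 3 (2E,6E,10E)-12-bromo-3,7,11-trimethyldodeca-2,6,10-trien-1-yl acetate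
Product: 6 (2E,6E,10E,14E,18E)-3,7,11,15,19,23-hexamethyl-13-(phenylsulfonyl)tetracosa-2,6,10,14,18,22-hexaen-1-yl acetate (racemic)
Conditions: n-BuLi, THF–DMPU, −78 °C; then 3, −78 → −40 °C
Reagents that add atoms: none
Why: In this Biellmann-type coupling the sulfonyl-stabilised allyl anion should alkylate at its α-carbon with the primary allylic bromide at −78 °C faster than it attacks the acetate, joining the two C15 units head to tail; the new sulfone-bearing centre is racemic and is removed in step 5.

Step 5
Reactants: 6 C30 sulfone acetate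
Product: 8 (2E,6E,10E,14E,18E)-3,7,11,15,19,23-hexamethyltetracosa-2,6,10,14,18,22-hexaen-1-ol (all-E-hexaprenol), via hydroxy sulfone 7 (not isolated)
Conditions: LiBHEt3, THF, 0 °C; then PdCl2(dppp) (cat.), LiBHEt3, 0 °C → rt
Reagents that add atoms: none
Why: LiBHEt3 first cleaves the acetate, so no allylic ester is left to ionise; zerovalent palladium formed from PdCl2(dppp) then ionises the allylic sulfone to a π-allylpalladium that should take hydride at the less substituted terminus, leaving the trisubstituted alkene in place with E geometry (palladium-catalysed reductive desulfonylation).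

Step 6
Reactants: 8 all-E-hexaprenol
Product: 9 all-E-hexaprenyl bromide
Conditions: PBr3, pyridine (cat.), Et2O, −10 °C
Reagents that add atoms: phosphorus tribromide BrP(Br)Br
Why: PBr3 converts the primary allylic alcohol to the bromide by SN2 at low temperature, the standard entry to all-E polyprenyl bromides.

Step 7
Reactants: 9 all-E-hexaprenyl bromide; 10 ethyl acetoacetate
Product: 11 ethyl 2-hexaprenyl-3-oxobutanoate (racemic)
Conditions: 10 (excess), NaH, THF, 0 °C; then 9, 0 °C → rt
Reagents that add atoms: none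
Why: C-alkylation of the sodium enolate with the primary allylic bromide (SN2, excess enolate against dialkylation) should attach the chain through its CH2 without allylic transposition; the new centre is racemic and is erased in step 8.

Step 8
Reactants: 11 ethyl 2-hexaprenyl-3-oxobutanoate
Product: 12 ethyl (Z)-2-hexaprenyl-3-(trifluoromethylsulfonyloxy)but-2-enoate
Conditions: NaH, THF, 0 °C; then PhNTf2, 0 °C → rt
Reagents that add atoms: N-phenylbis(trifluoromethanesulfonimide) O=S(=O)(N(c1ccccc1)S(=O)(=O)C(F)(F)F)C(F)(F)F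
Why: The sodium enolate of the α-substituted β-keto ester is held as a six-membered O–Na–O chelate, so O-triflation should give the Z enol triflate (triflate cis to the ester), and the neutral triflimide should leave the polyene alone.

Step 9
Reactants: 12 ethyl (Z)-2-hexaprenyl-3-(trifluoromethylsulfonyloxy)but-2-enoate
Product: 13 ethyl (Z)-2-hexaprenyl-3-(trimethylstannyl)but-2-enoate
Conditions: Me3SnSnMe3, Pd(PPh3)4 (cat.), LiCl, THF, 65 °C
Reagents that add atoms: hexamethylditin C[Sn](C)(C)[Sn](C)(C)C
Why: Palladium-catalysed stannylation of an enol triflate (oxidative addition of zerovalent palladium, transmetalation with the ditin, reductive elimination) proceeds with retention of alkene geometry, so tin should end up cis to the ester.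

Step 10
Reactants: 13 ethyl (Z)-2-hexaprenyl-3-(trimethylstannyl)but-2-enoate
Product: 14 (Z)-2-hexaprenyl-3-(trimethylstannyl)but-2-en-1-ol
Conditions: i-Bu2AlH, CH2Cl2, −78 → 0 °C; Rochelle salt work-up
Reagents that add atoms: none
Why: i-Bu2AlH should reduce the conjugated ester 1,2 to the allylic alcohol without touching the vinylstannane or the isolated alkenes.

Step 11
Reactants: 14 (Z)-2-hexaprenyl-3-(trimethylstannyl)but-2-en-1-ol
Product: 15 (Z)-2-hexaprenyl-3-(trimethylstannyl)but-2-enal
Conditions: MnO2, CH2Cl2, rt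
Reagents that add atoms: none
Why: MnO2 oxidises only the allylic alcohol, under neutral conditions that should avoid protodestannylation and keep tin cis to the formyl group.

Step 12
Reactants: 16 2-bromo-6-methylbenzoic acid
Product: 18 2-bromo-N,N-diethyl-6-methylbenzamide, via acid chloride 17 (not isolated)
Conditions: (COCl)2, DMF (cat.), CH2Cl2, 0 °C → rt; evaporate; then Et2NH (excess), CH2Cl2, 0 °C → rt
Reagents that add atoms: diethylamine CCNCC
Why: Acid chloride formation followed by amidation is reliable even for a 2,6-disubstituted benzoic acid and installs the tertiary amide that later serves as the internal acylating group.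

Step 13
Reactants: 18 2-bromo-N,N-diethyl-6-methylbenzamide; 15 (Z)-2-hexaprenyl-3-(trimethylstannyl)but-2-enal
Product: 24 2,8-dimethyl-3-hexaprenylnaphthalene-1,4-dione (target), via aryllithium 19 (not isolated), via lithium alkoxide 20 (not isolated), via vinyllithium 21 (not isolated), via hydroxynaphthalenone 22 (not isolated), via quinol 23 (not isolated)
Conditions: 18, t-BuLi (2 equiv), THF, −78 °C; then 15, −78 °C; then MeLi, −78 → 0 °C; aq. NH4Cl; then MnO2, CH2Cl2, rt
Reagents that add atoms: none
Why: Bromine–lithium exchange gives the ortho-lithiated benzamide 19, which adds 1,2 to the aldehyde of 15 (C4–C4a bond); MeLi then converts the trimethylstannyl group into the vinyllithium 21, which attacks the neighbouring diethylamide carbonyl (C1–C2 bond), and collapse with loss of diethylamine gives 22, which enolises to quinol 23 and is oxidised by MnO2 (which can also oxidise the carbinol of 22 directly) to the quinone. The closest known reaction type is the one-pot tandem metalation route to anthraquinones from ortho-lithiated N,N-diethylbenzamides and aryl aldehydes, combined with a Parham-type cyclisation in which the second carbanion is here a vinyllithium from tin–lithium exchange. Ring B is closed in an anionic [3+3] sense, the second bond by 6-exo-trig attack of the vinyllithium on the amide carbonyl, which the cis C2=C3 geometry places within reach. The only new stereocentre, the carbinol carbon C4 of 20 and 22, is formed racemic and is erased on aromatisation and oxidation. The step needs regiocontrol (C2 methyl next to the C1 carbonyl that is peri to the C8 methyl, chain next to C4), which is fixed by the bromine position on ring A and by the constitution and Z geometry of 15. It also needs chemoselectivity: the aryllithium should add to the aldehyde far faster than it exchanges with tin, MeLi should not attack the twisted 2,6-disubstituted amide at −78 °C, and the isolated trisubstituted alkenes of the chain are inert to the organolithiums and to MnO2.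

**Compound list**

1 | (2E,6E)-farnesyl acetate | CC(C)=CCC/C(C)=C/CC/C(C)=C/COC(C)=O | starting material
2 | (2E,6E,10E)-12-hydroxy-3,7,11-trimethyldodeca-2,6,10-trien-1-yl acetate | OC/C(C)=C/CC/C(C)=C/CC/C(C)=C/COC(C)=O | intermediate
3 | (2E,6E,10E)-12-bromo-3,7,11-trimethyldodeca-2,6,10-trien-1-yl acetate | BrC/C(C)=C/CC/C(C)=C/CC/C(C)=C/COC(C)=O | intermediate
4 | (2E,6E)-farnesyl bromide | CC(C)=CCC/C(C)=C/CC/C(C)=C/CBr | starting material
5 | (2E,6E)-farnesyl phenyl sulfone | CC(C)=CCC/C(C)=C/CC/C(C)=C/CS(=O)(=O)c1ccccc1 | intermediate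
6 | (2E,6E,10E,14E,18E)-3,7,11,15,19,23-hexamethyl-13-(phenylsulfonyl)tetracosa-2,6,10,14,18,22-hexaen-1-yl acetate (racemic) | CC(C)=CCC/C(C)=C/CC/C(C)=C/C(S(=O)(=O)c1ccccc1)C/C(C)=C/CC/C(C)=C/CC/C(C)=C/COC(C)=O | intermediate
7 | (2E,6E,10E,14E,18E)-3,7,11,15,19,23-hexamethyl-13-(phenylsulfonyl)tetracosa-2,6,10,14,18,22-hexaen-1-ol (racemic, formed as its lithium alkoxide) | CC(C)=CCC/C(C)=C/CC/C(C)=C/C(S(=O)(=O)c1ccccc1)C/C(C)=C/CC/C(C)=C/CC/C(C)=C/CO | intermediate
8 | all-E-hexaprenol, (2E,6E,10E,14E,18E)-3,7,11,15,19,23-hexamethyltetracosa-2,6,10,14,18,22-hexaen-1-ol | CC(C)=CCC/C(C)=C/CC/C(C)=C/CC/C(C)=C/CC/C(C)=C/CC/C(C)=C/CO | intermediate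
9 | all-E-hexaprenyl bromide | CC(C)=CCC/C(C)=C/CC/C(C)=C/CC/C(C)=C/CC/C(C)=C/CC/C(C)=C/CBr | intermediate
10 | ethyl acetoacetate | CCOC(=O)CC(C)=O | starting material
11 | ethyl 2-hexaprenyl-3-oxobutanoate (racemic) | CC(C)=CCC/C(C)=C/CC/C(C)=C/CC/C(C)=C/CC/C(C)=C/CC/C(C)=C/CC(C(C)=O)C(=O)OCC | intermediate
12 | ethyl (Z)-2-hexaprenyl-3-(trifluoromethylsulfonyloxy)but-2-enoate | CC(C)=CCC/C(C)=C/CC/C(C)=C/CC/C(C)=C/CC/C(C)=C/CC/C(C)=C/C/C(C(=O)OCC)=C(\C)OS(=O)(=O)C(F)(F)F | intermediate
13 | ethyl (Z)-2-hexaprenyl-3-(trimethylstannyl)but-2-enoate | CC(C)=CCC/C(C)=C/CC/C(C)=C/CC/C(C)=C/CC/C(C)=C/CC/C(C)=C/C/C(C(=O)OCC)=C(\C)[Sn](C)(C)C | intermediate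
14 | (Z)-2-hexaprenyl-3-(trimethylstannyl)but-2-en-1-ol | CC(C)=CCC/C(C)=C/CC/C(C)=C/CC/C(C)=C/CC/C(C)=C/CC/C(C)=C/C/C(CO)=C(\C)[Sn](C)(C)C | intermediate
15 | (Z)-2-hexaprenyl-3-(trimethylstannyl)but-2-enal | CC(C)=CCC/C(C)=C/CC/C(C)=C/CC/C(C)=C/CC/C(C)=C/CC/C(C)=C/C/C(C=O)=C(\C)[Sn](C)(C)C | intermediate
16 | 2-bromo-6-methylbenzoic acid | Cc1cccc(Br)c1C(=O)O | starting material
17 | 2-bromo-6-methylbenzoyl chloride | Cc1cccc(Br)c1C(Cl)=O | intermediate
18 | 2-bromo-N,N-diethyl-6-methylbenzamide | CCN(CC)C(=O)c1c(C)cccc1Br | intermediate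
19 | [2-(diethylcarbamoyl)-3-methylphenyl]lithium | CCN(CC)C(=O)c1c(C)cccc1[Li] | intermediate
20 | lithium alkoxide of N,N-diethyl-2-[(Z)-1-hydroxy-2-hexaprenyl-3-(trimethylstannyl)but-2-en-1-yl]-6-methylbenzamide (racemic) | CC(C)=CCC/C(C)=C/CC/C(C)=C/CC/C(C)=C/CC/C(C)=C/CC/C(C)=C/C/C(C(O[Li])c1cccc(C)c1C(=O)N(CC)CC)=C(\C)[Sn](C)(C)C | intermediate
21 | vinyllithium from 20 (lithium in place of tin, cis to the carbinol carbon; racemic) | CC(C)=CCC/C(C)=C/CC/C(C)=C/CC/C(C)=C/CC/C(C)=C/CC/C(C)=C/C/C(C(O[Li])c1cccc(C)c1C(=O)N(CC)CC)=C(\C)[Li] | intermediate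
22 | 4-hydroxy-3-hexaprenyl-2,8-dimethylnaphthalen-1(4H)-one (racemic) | CC(C)=CCC/C(C)=C/CC/C(C)=C/CC/C(C)=C/CC/C(C)=C/CC/C(C)=C/CC1=C(C)C(=O)c2c(C)cccc2C1O | intermediate
23 | 3-hexaprenyl-2,8-dimethylnaphthalene-1,4-diol | CC(C)=CCC/C(C)=C/CC/C(C)=C/CC/C(C)=C/CC/C(C)=C/CC/C(C)=C/Cc1c(C)c(O)c2c(C)cccc2c1O | intermediate
24 | 2,8-dimethyl-3-[(2E,6E,10E,14E,18E)-3,7,11,15,19,23-hexamethyltetracosa-2,6,10,14,18,22-hexaen-1-yl]naphthalene-1,4-dione (8-methylmenaquinone-6) | CC(C)=CCC/C(C)=C/CC/C(C)=C/CC/C(C)=C/CC/C(C)=C/CC/C(C)=C/CC1=C(C)C(=O)c2c(C)cccc2C1=O | target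

**Step count and risks**

Total step count: 13. Longest linear sequence: 11 steps (steps 1, 2, 4, 5, 6, 7, 8, 9, 10, 11, 13).

Steps most likely to fail:

Step 13. The tin–lithium exchange may be incomplete, or the vinyllithium may fail to acylate at the doubly ortho-substituted diethylamide and end up protonated as the uncyclised carbinol; proton transfer from the benzylic methyl group may also compete. The fallback sets out from 15 and 18 and forms the two bonds in separate flasks, with a lactone in place of the hindered amide as acyl acceptor and iodine–lithium exchange in place of tin–lithium exchange. Aryllithium 19 is added to 15 as before and the alkoxide 20 is lactonised (PPTS (cat.), toluene, 60 °C) to 3-[(Z)-1-hexaprenyl-2-(trimethylstannyl)prop-1-en-1-yl]-7-methyl-2-benzofuran-1(3H)-one F1. Iododestannylation (I2, CH2Cl2, 0 °C) gives the corresponding (Z)-vinyl iodide F2. Exchange with t-BuLi (2 equiv, THF–Et2O, −100 °C) gives the lithiated phthalide F3, whose vinyllithium adds to the lactone carbonyl through the oxygen-bridged alkoxide familiar from the Hauser annulation. Work-up should give 22, where the route is rejoined before the MnO2 oxidation.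

Step 9. Transmetalation at the hindered tetrasubstituted vinylpalladium may be slow, so that reduction, protodestannylation or loss of Z geometry takes over. The fallback sets out from 12 and replaces tin by bromine as the handle for the vinyl anion. Nickel-catalysed triflate–bromide exchange (Ni(cod)2 (cat., zerovalent nickel), LiBr, DMA–THF, rt) should give ethyl (Z)-3-bromo-2-hexaprenylbut-2-enoate F4. Reduction with i-Bu2AlH gives (Z)-3-bromo-2-hexaprenylbut-2-en-1-ol F5, and MnO2 gives (Z)-3-bromo-2-hexaprenylbut-2-enal F6. In the key step aryllithium 19 adds to F6 to give the bromo lithium alkoxide F7, and t-BuLi (2 equiv, −78 °C) effects bromine–lithium exchange to the vinyllithium 21, where the route is rejoined.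

Step 11. The tetrasubstituted stannyl enal may lose tin by protodestannylation or isomerise from Z to E during oxidation and purification, which would put the metal on the wrong side for ring closure. The fallback sets out from 13 and avoids the aldehyde by bringing C4 in at the carboxylic oxidation level. Treatment of 13 with MeNHOMe·HCl and i-PrMgCl (THF, −20 °C) should give (Z)-2-hexaprenyl-N-methoxy-N-methyl-3-(trimethylstannyl)but-2-enamide F8. Aryllithium 19 adds to F8 to give the chelated tetrahedral lithium adduct F9, MeLi converts this into the vinyllithium F10, and F10 closes onto the diethylamide. Aqueous work-up collapses both tetrahedral centres and should give the quinone 24 directly, without an oxidation, so the route is rejoined at 24.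

**Further compounds**

F1 | step 13 | 3-[(Z)-1-hexaprenyl-2-(trimethylstannyl)prop-1-en-1-yl]-7-methyl-2-benzofuran-1(3H)-one (racemic) | CC(C)=CCC/C(C)=C/CC/C(C)=C/CC/C(C)=C/CC/C(C)=C/CC/C(C)=C/C/C(C1OC(=O)c2c(C)cccc21)=C(\C)[Sn](C)(C)C
F2 | step 13 | 3-[(Z)-1-hexaprenyl-2-iodoprop-1-en-1-yl]-7-methyl-2-benzofuran-1(3H)-one (racemic) | CC(C)=CCC/C(C)=C/CC/C(C)=C/CC/C(C)=C/CC/C(C)=C/CC/C(C)=C/C/C(C1OC(=O)c2c(C)cccc21)=C(\C)I
F3 | step 13 | lithiated phthalide from F2 (lithium in place of iodine; racemic) | CC(C)=CCC/C(C)=C/CC/C(C)=C/CC/C(C)=C/CC/C(C)=C/CC/C(C)=C/C/C(C1OC(=O)c2c(C)cccc21)=C(\C)[Li]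
F4 | step 9 | ethyl (Z)-3-bromo-2-hexaprenylbut-2-enoate | CC(C)=CCC/C(C)=C/CC/C(C)=C/CC/C(C)=C/CC/C(C)=C/CC/C(C)=C/C/C(C(=O)OCC)=C(\C)Br
F5 | step 9 | (Z)-3-bromo-2-hexaprenylbut-2-en-1-ol | CC(C)=CCC/C(C)=C/CC/C(C)=C/CC/C(C)=C/CC/C(C)=C/CC/C(C)=C/C/C(CO)=C(\C)Br
F6 | step 9 | (Z)-3-bromo-2-hexaprenylbut-2-enal | CC(C)=CCC/C(C)=C/CC/C(C)=C/CC/C(C)=C/CC/C(C)=C/CC/C(C)=C/C/C(C=O)=C(\C)Br
F7 | step 9 | lithium alkoxide of 2-[(Z)-3-bromo-1-hydroxy-2-hexaprenylbut-2-en-1-yl]-N,N-diethyl-6-methylbenzamide (racemic) | CC(C)=CCC/C(C)=C/CC/C(C)=C/CC/C(C)=C/CC/C(C)=C/CC/C(C)=C/C/C(C(O[Li])c1cccc(C)c1C(=O)N(CC)CC)=C(\C)Br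
F8 | step 11 | (Z)-2-hexaprenyl-N-methoxy-N-methyl-3-(trimethylstannyl)but-2-enamide | CC(C)=CCC/C(C)=C/CC/C(C)=C/CC/C(C)=C/CC/C(C)=C/CC/C(C)=C/C/C(C(=O)N(C)OC)=C(\C)[Sn](C)(C)C
F9 | step 11 | tetrahedral lithium adduct of aryllithium 19 and F8 (racemic) | CC(C)=CCC/C(C)=C/CC/C(C)=C/CC/C(C)=C/CC/C(C)=C/CC/C(C)=C/C/C(C(O[Li])(N(C)OC)c1cccc(C)c1C(=O)N(CC)CC)=C(\C)[Sn](C)(C)C
F10 | step 11 | vinyllithium from F9 (lithium in place of tin; racemic) | CC(C)=CCC/C(C)=C/CC/C(C)=C/CC/C(C)=C/CC/C(C)=C/CC/C(C)=C/C/C(C(O[Li])(N(C)OC)c1cccc(C)c1C(=O)N(CC)CC)=C(\C)[Li]
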